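The single product can itself take up reagent, so the bis adduct beside it needs a scale with a zero.

| flask | starting material | reagent | remark | time |
|---|---|---|---|---|
| Saturday's | 0.037 M | 0.0825 M | run made earlier |  |
| Tuesday's | 0.083 M | 0.0825 M | run made earlier |  |
| Sunday's | 0.055 M | 0.041 M | run made earlier |  |
| flask | 0.055 M | 0.0825 M |  | 80 min |

- Saturday's (time / min: starting material / %, single product / %, bis adduct / %): 6.00: 96.2, 1.7, 2.8; 10.0: 94.9, 4.2, 0; 20.0: 92.7, 7.0, 0.7; 30.0: 88.5, 10.6, 1.7; 50.0: 85.5, 13.9, 0; 80.0: 77.7, 21.3, 0
- Tuesday's (time / min: starting material / %, single product / %, bis adduct / %): 6.00: 96.6, 4.1, 0.9; 10.0: 96.2, 1.7, 0; 20.0: 93.5, 9.4, 0; 30.0: 90.8, 9.8, 0; 50.0: 86.3, 14.7, 0.6; 80.0: 77.9, 21.0, 0.9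
- Sunday's (time / min: starting material / %, single product / %, bis adduct / %): 15.0: 96.7, 1.9, 0; 30.0: 95.2, 3.8, 1.3; 50.0: 90.6, 8.0, 1.7; 60.0: 92.0, 9.0, 0.6; 80.0: 87.0, 10.7, 0.4

(readings scatter by 1 percentage point)

- candidate steps: reagent + tris adduct -> tetra adduct; reagent + bis adduct -> tris adduct; reagent <-> dormant form; reagent + single product -> bis adduct; starting material + reagent -> single product

* how much starting material there is at 80 min, in percent of the starting material charged
* how much single product there is at 80 min, in percent of the starting material charged
* how much bis adduct there is at 80 min, in percent of the starting material charged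
* how much tris adduct there is at 80 min, in percent of the starting material charged

The bench rule of thumb for such a zero is that the sites are alike and reagent lands on them by chance. With 4 like sites a single product keeps 3, so its selectivity factor, the rate constant of its step over that of the first step, would be 0.750. Call the dose the natural logarithm of starting material charged over starting material left. A single product has on average seen half of that dose, so at small dose the adduct beyond single product, per single product, is the selectivity factor times half the dose. By chance this gives the dose times the chance coefficient 0.375.

Saturday's and Tuesday's runs used the flask's reagent, c(reagent) = 0.0825 M, and bracket its starting material. Their means at 80 min are 77.8% starting material and 21.2% single product, and this reckoning takes those for the flask. The dose is then 0.251, so chance predicts 1.99% bis adduct. The same two runs read 0.450%, less than chance, with a scatter of 1 percentage point on each reading. At 22.6% of the chance value the rule stops working, and the reading gives a selectivity factor near 0.170.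

The forecast gave 77.8% starting material, 21.2% single product, 0.9% bis adduct and 0.05% tris adduct. Its bis adduct stands above this reckoning's, and it read the low level as “which suggests the second step is not faster than the first”.

The flask gives 78.3%, 21.3%, 0.295% and 0.0623%, each within the forecast's range.

    reagent + tris adduct → tetra adduct (k = 1.60 M⁻¹ h⁻¹)
    reagent + bis adduct → tris adduct (k = 7.00 M⁻¹ h⁻¹)
    reagent ⇌ dormant form (K = 0.910, k = 0.250 h⁻¹)
    reagent + single product → bis adduct (k = 0.370 M⁻¹ h⁻¹)
    starting material + reagent → single product (k = 2.80 M⁻¹ h⁻¹)

The flask keeps 78.3% of its starting material because of the length of the run: left ten times as long, it keeps 31.5%. Its bis and tris adduct stand at 1.68% of its single product against a chance value of 9.17%, which gives a selectivity factor of 0.137. The neighbour flask charged with 0.050 M of reagent reaches a smaller dose, and its bis and tris adduct stand at 1.00% of its single product against a chance value of 5.54%, a selectivity factor of 0.136.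

The readings stem from a simulated flask on assumed constants; the scatter is artificial.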